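**Retrosynthetic overview**

1. Target 29 ⇐ late acylation of O11 (tertiary alkoxide + angelic anhydride) and O6 (Yamaguchi esterification) of the (1(10)Z,4E)-germacradien-12,8-olide core 22.
2. Ten-membered carbocycle of 22 ⇐ Ramberg–Bäcklund ring contraction of the eleven-membered cyclic sulfone 19, in which SO2 bridges C1 and C10. The enabling feature is the isolated (Z)-trisubstituted C1=C10 alkene flanked by the C2 and C9 methylenes: its cis geometry is the one a ten-membered ring already holding the (E)-C4=C5 alkene imposes on the episulfone.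
3. Eleven-membered thiacycle 18 ⇐ intramolecular S-alkylation of a C10 thiolate on C1–Cl; C10 is a traceless centre that needs no control.
4. γ-Lactone and C6/C7/C8 ⇐ boron syn-aldol of enone 6 with 3-(acetylsulfanyl)butanal, lactonisation of O8 onto the dioxolanone (acetone leaves, O11–H is unmasked), then Felkin–Anh reduction at C6; C11 comes from the chiral pool.
5. Enone 6 ⇐ (R)-citramalic acid (C6, C7, C11, C12, C13) + carboaluminated 5-chloropent-1-yne (C1–C5, C15). Ring order: dioxolanone (temporary), γ-lactone, eleven-membered thiacycle, ten-membered carbocycle.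

Key step: step 11

Remark: locants C1–C15 in the text are those of the germacrane skeleton of the target (ring alkenes C1=C10 and C4=C5, lactone carbonyl C12 on C11, lactone oxygen on C8, ester oxygens on C6 and C11).
Remark: the sulfur-bearing carbon C10 is carried as a mixture of epimers in 9 and 11–21 and is left undefined in their SMILES; it becomes sp2 in step 11.
Remark: (−)-Ipc2BOTf is assumed to direct the (Z)-enol borinate to the Si face of the aldehyde, as is usual for methylene ketones; if the enantiomeric syn pair at C7/C8 forms, the (+)-reagent is used instead.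

**Route**

Step 1
Reactants: 1 (R)-citramalic acid [(2R)-2-hydroxy-2-methylbutanedioic acid]
Product: 2 2-[(4R)-2,2,4-trimethyl-5-oxo-1,3-dioxolan-4-yl]acetic acid
Conditions: Me2C(OMe)2 (excess), TsOH·H2O (cat.), acetone, rt
Reagents that add atoms: 2,2-dimethoxypropane, COC(C)(C)OC
Why: Acid-catalysed acetonide formation (transacetalisation) should select the five-membered dioxolanone of the α-hydroxy acid, which leaves the CH2CO2H arm free, masks O11–H and C12 together, and does not touch the stereocentre.

Step 2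
Reactants: 2 2-[(4R)-2,2,4-trimethyl-5-oxo-1,3-dioxolan-4-yl]acetic acid
Product: 3 2-[(4R)-2,2,4-trimethyl-5-oxo-1,3-dioxolan-4-yl]acetyl chloride
Conditions: (COCl)2, DMF (cat.), CH2Cl2, 0 °C → rt; volatiles removed, used crude
Reagents that add atoms: oxalyl chloride, O=C(Cl)C(=O)Cl
Why: Acid chloride formation through the Vilsmeier-type chloroiminium catalyst is neutral enough to leave the dioxolanone intact.

Step 3
Reactants: 3 2-[(4R)-2,2,4-trimethyl-5-oxo-1,3-dioxolan-4-yl]acetyl chloride; 4 5-chloropent-1-yne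
Product: 6 (5R)-5-[(3E)-7-chloro-4-methyl-2-oxohept-3-en-1-yl]-2,2,5-trimethyl-1,3-dioxolan-4-one, via alkenylalane 5 (not isolated)
Conditions: 4, Me3Al (2 equiv), Cp2ZrCl2 (0.25 equiv), CH2Cl2, 0 °C → rt; excess Me3Al removed in vacuo; then 3, Pd(PPh3)4 (5 mol %), THF, 0 °C → rt
Reagents that add atoms: trimethylaluminium, C[Al](C)C
Why: Negishi zirconium-catalysed syn-carboalumination puts methyl and aluminium cis on the terminal alkyne, and acylation of the alkenylalane under zerovalent palladium catalysis proceeds with retention, so the (E)-trisubstituted C4=C5 alkene (C15 from Me3Al) is fixed here and the enone is left with a single enolisable α-methylene (C7).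

Step 4
Reactants: 7 (E)-but-2-enal; 8 thioacetic acid
Product: 9 S-(4-oxobutan-2-yl) ethanethioate [3-(acetylsulfanyl)butanal] (racemic)
Conditions: Et3N (cat.), CH2Cl2, 0 °C → rt
Reagents that add atoms: none
Why: Thia-Michael addition of the thioacid to the enal places sulfur on the methyl-bearing β-carbon (future C10 with C14); its configuration is irrelevant.

Step 5
Reactants: 6 (5R)-5-[(3E)-7-chloro-4-methyl-2-oxohept-3-en-1-yl]-2,2,5-trimethyl-1,3-dioxolan-4-one; 9 S-(4-oxobutan-2-yl) ethanethioate
Product: 12 S-[(4R,5R,7E)-11-chloro-4-hydroxy-8-methyl-6-oxo-5-[(4R)-2,2,4-trimethyl-5-oxo-1,3-dioxolan-4-yl]undec-7-en-2-yl] ethanethioate (aldol adduct; 7R,8R,11R in skeleton locants), via enol borinate 10 (not isolated), via boron aldolate 11 (not isolated)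
Conditions: (−)-Ipc2BOTf (1.5 equiv), i-Pr2NEt (2 equiv), CH2Cl2, −78 °C; 9, −78 → −20 °C; then MeOH, pH 7 buffer, 30% H2O2, 0 °C
Reagents that add atoms: none
Why: Ipc2B-mediated ketone syn-aldol reaction: soft enolisation can occur only at the C7 methylene, the (Z)-enol borinate reacts through a closed chair (Zimmerman–Traxler) transition state so that C7 and C8 emerge syn, and the isopinocampheyl ligands are relied on to select the aldehyde Si face, which sets (8R) and with it (7R); the remote C10 centre of 9 has no influence in a closed transition state.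

Step 6
Reactants: 12 aldol adduct
Product: 14 (3R,4R,5R)-5-[2-(acetylsulfanyl)propyl]-4-[(2E)-6-chloro-3-methylhex-2-enoyl]-3-methyl-3-[(trimethylsilyl)oxy]oxolan-2-one, via hydroxy lactone 13 (not isolated)
Conditions: CSA (10 mol %), CH2Cl2, rt; then 2,6-lutidine, Me3SiOTf, −78 °C
Reagents that add atoms: trimethylsilyl trifluoromethanesulfonate, C[Si](C)(C)OS(=O)(=O)C(F)(F)F
Why: Acid-catalysed intramolecular transesterification (5-exo-trig γ-lactonisation): O8 attacks the dioxolanone carbonyl, the acetonide leaves as acetone and uncovers O11–H, so only the 12,8-olide can form and the syn-aldol relationship becomes the trans ring fusion; silylation of the tertiary hydroxyl (silyl triflate/lutidine) then removes a chelating, acidic site before the reduction.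

Step 7
Reactants: 14 (3R,4R,5R)-5-[2-(acetylsulfanyl)propyl]-4-[(2E)-6-chloro-3-methylhex-2-enoyl]-3-methyl-3-[(trimethylsilyl)oxy]oxolan-2-one
Product: 15 (3R,4R,5R)-5-[2-(acetylsulfanyl)propyl]-4-[(1S,2E)-6-chloro-1-hydroxy-3-methylhex-2-en-1-yl]-3-methyl-3-[(trimethylsilyl)oxy]oxolan-2-one
Conditions: LiBH(s-Bu)3 (1.1 equiv), THF, −78 °C; AcOH quench at −78 °C
Reagents that add atoms: none
Why: Felkin–Anh-controlled 1,2-reduction of the β,β-disubstituted enone by a bulky, non-chelating hydride: the carbonyl on ring carbon C7 should be attacked anti to the quaternary, silyloxy-bearing C11 and past the C8–H side, giving the (6S)-alcohol, and the cold acidic quench keeps the new alkoxide from attacking the lactone.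

Step 8
Reactants: 15 (6S)-allylic alcohol
Product: 16 (3R,4S,5R)-5-[2-(acetylsulfanyl)propyl]-4-[(1S,2E)-1-{[tert-butyl(dimethyl)silyl]oxy}-6-chloro-3-methylhex-2-en-1-yl]-3-methyl-3-[(trimethylsilyl)oxy]oxolan-2-one
Conditions: t-BuMe2SiOTf, 2,6-lutidine, CH2Cl2, −78 → 0 °C
Reagents that add atoms: tert-butyldimethylsilyl trifluoromethanesulfonate, CC(C)(C)[Si](C)(C)OS(=O)(=O)C(F)(F)F
Why: Silylation (silyl triflate/2,6-lutidine) of the only free hydroxyl, so that base cannot later move the lactone from O8 to O6 and the two hydroxyls stay distinguishable for the two esterifications.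

Step 9
Reactants: 16 bis-silyl ether chloro thioacetate
Product: 18 eleven-membered cyclic sulfide (4E,6S,7S,8R,11R)-6-{[tert-butyl(dimethyl)silyl]oxy}-11-hydroxy-1,10-seco-1,10-epithiogermacr-4-en-12,8-olide, via seco-thiol 17 (not isolated)
Conditions: K2CO3 (3 equiv), NaI (0.2 equiv), degassed MeOH/DMF (1:4), 2 mM, 45 °C; aq. citric acid work-up
Reagents that add atoms: none
Why: Intramolecular thiolate S-alkylation (thioether synthesis with Finkelstein catalysis): carbonate in methanol cleaves the thioacetate and the tertiary trimethylsilyl ether, and the soft secondary thiolate displaces the primary halide at high dilution to close the eleven-membered ring, a size made accessible by the long C–S bonds, the (E)-alkene and the fused lactone.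

Step 10
Reactants: 18 eleven-membered cyclic sulfide
Product: 19 eleven-membered cyclic sulfone (S,S-dioxide of 18)
Conditions: (NH4)6Mo7O24·4H2O (10 mol %), 30% H2O2 (5 equiv), EtOH, 0 °C → rt
Reagents that add atoms: hydrogen peroxide, OO
Why: Molybdate-catalysed peroxide oxidation of sulfide to sulfone; sulfur is far more nucleophilic than the trisubstituted alkene, which has no free allylic hydroxyl to direct epoxidation.

Step 11
Reactants: 19 eleven-membered cyclic sulfone
Product: 22 (1(10)Z,4E,6S,7S,8R,11R)-6-{[tert-butyl(dimethyl)silyl]oxy}-11-hydroxygermacra-1(10),4-dien-12,8-olide, via α-bromo sulfone 20 (not isolated), via cis-fused episulfone 21 (not isolated)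
Conditions: BrCF2CF2Br (5 equiv), KOH/Al2O3 (excess), t-BuOH/CH2Cl2, 0 °C → rt; aq. citric acid work-up
Reagents that add atoms: none
Why: One-pot Ramberg–Bäcklund reaction: KOH on alumina deprotonates an α-sulfonyl carbon (C1 or C10, both lead to the same alkene), the carbanion is brominated by BrCF2CF2Br (which collapses to CF2=CF2 and bromide, so no carbene is formed), and deprotonation at the other α-carbon triggers 1,3-displacement of bromide to episulfone 21, which loses SO2 cheletropically with retention. The closest known reaction type is the ring contraction of cyclic sulfones to cycloalkenes, which is established for strained medium-ring alkenes in sesquiterpenoid lactones. The ten-membered carbocycle is closed by contraction of the eleven-membered ring: a 3-exo-tet C1–C10 bond formation within the sulfone, followed by extrusion of the one-atom sulfur bridge. No stereocentre is created; C6, C7, C8 and C11 carry no acidic hydrogen (C11 is quaternary) and should pass unchanged, and the C10 epimers converge. The selectivity needed is the Z geometry at C1=C10: it corresponds to the cis-fused episulfone, which a ten-membered ring already holding the (4E)-alkene should accommodate with the least strain, and the episulfone C1–H is acidic enough to allow equilibration to this isomer before SO2 is lost. Chemoselectivity rests on the sulfone α-hydrogens being the only acidic C–H bonds; a lactone opened on the basic support should re-close to the 12,8-olide on acidic work-up because O6 is silylated.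

Step 12
Reactants: 22 (1(10)Z,4E,6S,7S,8R,11R)-6-{[tert-butyl(dimethyl)silyl]oxy}-11-hydroxygermacra-1(10),4-dien-12,8-olide; 23 angelic anhydride [(2Z)-2-methylbut-2-enoic anhydride]
Product: 25 (1(10)Z,4E,6S,7S,8R,11R)-11-(angeloyloxy)-6-{[tert-butyl(dimethyl)silyl]oxy}germacra-1(10),4-dien-12,8-olide, via lithium alkoxide 24 (not isolated)
Conditions: LiN(SiMe3)2 (1.05 equiv), THF, −78 °C; 23 (2 equiv), −78 → −20 °C; aq. NH4Cl
Reagents that add atoms: none
Why: Acylation of a tertiary lithium alkoxide with the anhydride: the hindered α-hydroxy lactone is activated as its alkoxide and the symmetric anhydride transfers the (Z)-2-methylbut-2-enoyl group at low temperature without a nucleophilic catalyst, conditions under which an angelate should not isomerise to the tiglate; C11 is not touched at carbon, so its configuration is retained.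

Step 13
Reactants: 25 11-angelate 6-silyl ether
Product: 26 (1(10)Z,4E,6S,7R,8R,11R)-11-(angeloyloxy)-6-hydroxygermacra-1(10),4-dien-12,8-olide
Conditions: Bu4NF, AcOH (1:1), THF, 0 °C → rt
Reagents that add atoms: none
Why: Fluoride-mediated desilylation buffered with acetic acid, so that neither a free alkoxide (translactonisation to O6, ester cleavage) nor a strong acid (transannular cyclisation of the 1,5-diene) is present.

Step 14
Reactants: 26 (1(10)Z,4E,6S,7R,8R,11R)-11-(angeloyloxy)-6-hydroxygermacra-1(10),4-dien-12,8-olide; 27 angelic acid [(2Z)-2-methylbut-2-enoic acid]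
Product: 29 (1(10)Z,4E,6S,7S,8R,11R)-6,11-bis(angeloyloxy)germacra-1(10),4-dien-12,8-olide (target), via mixed anhydride 28 (not isolated)
Conditions: 27 (3 equiv), 2,4,6-Cl3C6H2COCl (3 equiv), Et3N (6 equiv), toluene, rt; then 26, toluene, 60 °C
Reagents that add atoms: none
Why: Yamaguchi esterification through the mixed 2,4,6-trichlorobenzoic anhydride: the secondary allylic hydroxyl attacks the less hindered angeloyl carbonyl, and leaving out DMAP and keeping the temperature moderate should avoid angelate-to-tiglate isomerisation and Cope rearrangement of the 1,5-diene.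

**Compound list**

1 | (R)-citramalic acid | O=C(O)[C@](C)(O)CC(=O)O | starting material
2 | 2-[(4R)-2,2,4-trimethyl-5-oxo-1,3-dioxolan-4-yl]acetic acid | O=C1OC(C)(C)O[C@]1(C)CC(=O)O | intermediate
3 | 2-[(4R)-2,2,4-trimethyl-5-oxo-1,3-dioxolan-4-yl]acetyl chloride | O=C1OC(C)(C)O[C@]1(C)CC(=O)Cl | intermediate
4 | 5-chloropent-1-yne | C#CCCCCl | starting material
5 | [(1E)-5-chloro-2-methylpent-1-en-1-yl]dimethylalane | C[Al](C)/C=C(\C)CCCCl | intermediate
6 | (5R)-5-[(3E)-7-chloro-4-methyl-2-oxohept-3-en-1-yl]-2,2,5-trimethyl-1,3-dioxolan-4-one | O=C1OC(C)(C)O[C@]1(C)CC(=O)/C=C(\C)CCCCl | intermediate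
7 | (E)-but-2-enal | C/C=C/C=O | starting material
8 | thioacetic acid | CC(=O)S | starting material
9 | S-(4-oxobutan-2-yl) ethanethioate (racemic) | CC(CC=O)SC(C)=O | intermediate
10 | (Z)-enol diisopinocampheylborinate of 6 | O=C1OC(C)(C)O[C@]1(C)/C=C(OB([C@@H]2C[C@@H]3C[C@H]([C@H]2C)C3(C)C)[C@@H]2C[C@@H]3C[C@H]([C@H]2C)C3(C)C)/C=C(\C)CCCCl | intermediate
11 | O8-diisopinocampheylboryl aldolate of 12 | CC(=O)SC(C)C[C@@H](OB([C@@H]2C[C@@H]3C[C@H]([C@H]2C)C3(C)C)[C@@H]2C[C@@H]3C[C@H]([C@H]2C)C3(C)C)[C@@H](C(=O)/C=C(\C)CCCCl)[C@@]1(C)OC(C)(C)OC1=O | intermediate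
12 | S-[(4R,5R,7E)-11-chloro-4-hydroxy-8-methyl-6-oxo-5-[(4R)-2,2,4-trimethyl-5-oxo-1,3-dioxolan-4-yl]undec-7-en-2-yl] ethanethioate | CC(=O)SC(C)C[C@@H](O)[C@@H](C(=O)/C=C(\C)CCCCl)[C@@]1(C)OC(C)(C)OC1=O | intermediate
13 | (3R,4R,5R)-5-[2-(acetylsulfanyl)propyl]-4-[(2E)-6-chloro-3-methylhex-2-enoyl]-3-hydroxy-3-methyloxolan-2-one | CC(=O)SC(C)C[C@H]1OC(=O)[C@](C)(O)[C@@H]1C(=O)/C=C(\C)CCCCl | intermediate
14 | (3R,4R,5R)-5-[2-(acetylsulfanyl)propyl]-4-[(2E)-6-chloro-3-methylhex-2-enoyl]-3-methyl-3-[(trimethylsilyl)oxy]oxolan-2-one | CC(=O)SC(C)C[C@H]1OC(=O)[C@](C)(O[Si](C)(C)C)[C@@H]1C(=O)/C=C(\C)CCCCl | intermediate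
15 | (3R,4R,5R)-5-[2-(acetylsulfanyl)propyl]-4-[(1S,2E)-6-chloro-1-hydroxy-3-methylhex-2-en-1-yl]-3-methyl-3-[(trimethylsilyl)oxy]oxolan-2-one | CC(=O)SC(C)C[C@H]1OC(=O)[C@](C)(O[Si](C)(C)C)[C@@H]1[C@@H](O)/C=C(\C)CCCCl | intermediate
16 | (3R,4S,5R)-5-[2-(acetylsulfanyl)propyl]-4-[(1S,2E)-1-{[tert-butyl(dimethyl)silyl]oxy}-6-chloro-3-methylhex-2-en-1-yl]-3-methyl-3-[(trimethylsilyl)oxy]oxolan-2-one | CC(=O)SC(C)C[C@H]1OC(=O)[C@](C)(O[Si](C)(C)C)[C@@H]1[C@@H](O[Si](C)(C)C(C)(C)C)/C=C(\C)CCCCl | intermediate
17 | (3R,4S,5R)-4-[(1S,2E)-1-{[tert-butyl(dimethyl)silyl]oxy}-6-chloro-3-methylhex-2-en-1-yl]-3-hydroxy-3-methyl-5-(2-sulfanylpropyl)oxolan-2-one | CC(S)C[C@H]1OC(=O)[C@](C)(O)[C@@H]1[C@@H](O[Si](C)(C)C(C)(C)C)/C=C(\C)CCCCl | intermediate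
18 | (4E,6S,7S,8R,11R)-6-{[tert-butyl(dimethyl)silyl]oxy}-11-hydroxy-1,10-seco-1,10-epithiogermacr-4-en-12,8-olide (eleven-membered cyclic sulfide, S between C1 and C10) | CC3C[C@H]1OC(=O)[C@](C)(O)[C@@H]1[C@@H](O[Si](C)(C)C(C)(C)C)/C=C(\C)CCCS3 | intermediate
19 | S,S-dioxide of 18 (eleven-membered cyclic sulfone) | CC3C[C@H]1OC(=O)[C@](C)(O)[C@@H]1[C@@H](O[Si](C)(C)C(C)(C)C)/C=C(\C)CCCS3(=O)=O | intermediate
20 | α-bromo sulfone of 19 (drawn with bromine on C1; the C10 regioisomer reacts alike) | CC3C[C@H]1OC(=O)[C@](C)(O)[C@@H]1[C@@H](O[Si](C)(C)C(C)(C)C)/C=C(\C)CCC(Br)S3(=O)=O | intermediate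
21 | cis-fused episulfone (thiirane 1,1-dioxide spanning C1 and C10 on the ten-membered ring; one of the two cis-fused faces drawn) | C[C@@]12C[C@H]3OC(=O)[C@](C)(O)[C@@H]3[C@@H](O[Si](C)(C)C(C)(C)C)/C=C(\C)CC[C@@H]1S2(=O)=O | intermediate
22 | (1(10)Z,4E,6S,7S,8R,11R)-6-{[tert-butyl(dimethyl)silyl]oxy}-11-hydroxygermacra-1(10),4-dien-12,8-olide | CC(C)(C)[Si](C)(C)O[C@H]1/C=C(\C)CC/C=C(/C)C[C@H]2OC(=O)[C@](C)(O)[C@H]12 | intermediate
23 | angelic anhydride | C/C=C(/C)C(=O)OC(=O)/C(C)=C\C | starting material
24 | lithium 11-alkoxide of 22 | CC(C)(C)[Si](C)(C)O[C@H]1/C=C(\C)CC/C=C(/C)C[C@H]2OC(=O)[C@](C)([O-])[C@H]12.[Li+] | intermediate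
25 | (1(10)Z,4E,6S,7S,8R,11R)-11-(angeloyloxy)-6-{[tert-butyl(dimethyl)silyl]oxy}germacra-1(10),4-dien-12,8-olide | CC(C)(C)[Si](C)(C)O[C@H]1/C=C(\C)CC/C=C(/C)C[C@H]2OC(=O)[C@](C)(OC(=O)/C(C)=C\C)[C@H]12 | intermediate
26 | (1(10)Z,4E,6S,7R,8R,11R)-11-(angeloyloxy)-6-hydroxygermacra-1(10),4-dien-12,8-olide | O[C@H]1/C=C(\C)CC/C=C(/C)C[C@H]2OC(=O)[C@](C)(OC(=O)/C(C)=C\C)[C@H]12 | intermediate
27 | angelic acid | C/C=C(/C)C(=O)O | starting material
28 | angelic 2,4,6-trichlorobenzoic anhydride | C/C=C(/C)C(=O)OC(=O)c1c(Cl)cc(Cl)cc1Cl | intermediate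
29 | (1(10)Z,4E,6S,7S,8R,11R)-6,11-bis(angeloyloxy)germacra-1(10),4-dien-12,8-olide | C/C=C(/C)C(=O)O[C@H]1/C=C(\C)CC/C=C(/C)C[C@H]2OC(=O)[C@](C)(OC(=O)/C(C)=C\C)[C@H]12 | target

**Step count and risks**

Total step count: 14. Longest linear sequence: 13 steps (steps 1–3 and 5–14, from 1 to 29); step 4 is a one-step side branch.

The three steps most likely to fail:

Step 5 (aldol). The enol borinate may lose its β-oxygen (opening of the dioxolanone by elimination) before it adds, or the boron ligands may give poor facial selection against the bias of the quaternary C11. The fallback sets out from 6 and comes back at 13 as its single (10R) epimer; it fixes the aldehyde face by 1,3-anti induction in an open transition state and uses no metal enolate. Commercial ethyl (S)-3-hydroxybutanoate is protected with 4-methoxybenzyl 2,2,2-trichloroacetimidate (CSA cat., CH2Cl2) to ethyl (3S)-3-[(4-methoxybenzyl)oxy]butanoate F1 and reduced (i-Bu2AlH, CH2Cl2, −78 °C) to (3S)-3-[(4-methoxybenzyl)oxy]butanal F2. Enone 6 is converted (Me3SiOTf, Et3N, CH2Cl2, 0 °C) into its (Z)-trimethylsilyl dienol ether F3. A Mukaiyama aldol addition of F3 to F2 (BF3·OEt2, CH2Cl2, −78 °C) followed by CSA-induced lactonisation should give (3R,4R,5R)-4-[(2E)-6-chloro-3-methylhex-2-enoyl]-3-hydroxy-5-{(2S)-2-[(4-methoxybenzyl)oxy]propyl}-3-methyloxolan-2-one F4; C7, α to the ketone, can settle in the favoured all-trans arrangement. DDQ (CH2Cl2/pH 7 buffer) then frees (3R,4R,5R)-4-[(2E)-6-chloro-3-methylhex-2-enoyl]-3-hydroxy-5-[(2S)-2-hydroxypropyl]-3-methyloxolan-2-one F5, and a Mitsunobu reaction with thioacetic acid (PPh3, DIAD, THF, 0 °C, inversion) returns to 13, which is silylated as in the second half of step 6.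

Step 11 (key step). In the heterogeneous one-pot procedure the lactone may be attacked or hydrolysed faster than the sulfone is halogenated, the α-carbon may be brominated twice, or the episulfone may collapse to an E/Z mixture. The fallback sets out from 19 and comes back at 22; it separates halogenation from contraction so that the base step runs briefly on a defined halosulfone with a soluble, non-nucleophilic base. Sulfone 19 is deprotonated (LiN(SiMe3)2, 2.1 equiv, THF, −78 °C) and chlorinated with hexachloroethane to the α-chloro sulfone F6, which is isolated. Treatment with KOt-Bu (THF, −78 → 0 °C) should then give 22 by the classical two-stage Ramberg–Bäcklund reaction.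

Step 9 (macrocyclisation). Intermolecular S-alkylation (oligomers) or disulfide formation may outrun closure of the eleven-membered ring. The fallback sets out from 16 and comes back at 18; it closes a larger ring under thermodynamic control and then removes one sulfur atom. The chloride of 16 is displaced with KSAc (NaI, DMF) to give the bis(thioacetate) F7. Methanolysis under air (K2CO3 cat., MeOH, high dilution) should give the twelve-membered cyclic disulfide F8 by reversible disulfide exchange. Sulfur extrusion with P(NEt2)3 (THF, rt) then contracts it to sulfide 18: the phosphine attacks the less hindered sulfur on C1 and the secondary thiolate on C10 displaces it at the primary carbon.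

Further compounds
F1 | step 5 | ethyl (3S)-3-[(4-methoxybenzyl)oxy]butanoate | CCOC(=O)C[C@H](C)OCc1ccc(OC)cc1
F2 | step 5 | (3S)-3-[(4-methoxybenzyl)oxy]butanal | O=CC[C@H](C)OCc1ccc(OC)cc1
F3 | step 5 | (5R)-5-{(1Z,3E)-7-chloro-4-methyl-2-[(trimethylsilyl)oxy]hepta-1,3-dien-1-yl}-2,2,5-trimethyl-1,3-dioxolan-4-one | O=C1OC(C)(C)O[C@]1(C)/C=C(O[Si](C)(C)C)/C=C(\C)CCCCl
F4 | step 5 | (3R,4R,5R)-4-[(2E)-6-chloro-3-methylhex-2-enoyl]-3-hydroxy-5-{(2S)-2-[(4-methoxybenzyl)oxy]propyl}-3-methyloxolan-2-one | C[C@H](OCc1ccc(OC)cc1)C[C@H]1OC(=O)[C@](C)(O)[C@@H]1C(=O)/C=C(\C)CCCCl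
F5 | step 5 | (3R,4R,5R)-4-[(2E)-6-chloro-3-methylhex-2-enoyl]-3-hydroxy-5-[(2S)-2-hydroxypropyl]-3-methyloxolan-2-one | C[C@H](O)C[C@H]1OC(=O)[C@](C)(O)[C@@H]1C(=O)/C=C(\C)CCCCl
F6 | step 11 | α-chloro sulfone of 19 (chlorine on C1) | CC3C[C@H]1OC(=O)[C@](C)(O)[C@@H]1[C@@H](O[Si](C)(C)C(C)(C)C)/C=C(\C)CCC(Cl)S3(=O)=O
F7 | step 9 | bis(thioacetate) (C1 chloride of 16 replaced by acetylsulfanyl) | CC(=O)SC(C)C[C@H]1OC(=O)[C@](C)(O[Si](C)(C)C)[C@@H]1[C@@H](O[Si](C)(C)C(C)(C)C)/C=C(\C)CCCSC(C)=O
F8 | step 9 | twelve-membered cyclic disulfide (S–S between C1 and C10; 6-silyl ether, 11-hydroxy, 12,8-olide) | CC3C[C@H]1OC(=O)[C@](C)(O)[C@@H]1[C@@H](O[Si](C)(C)C(C)(C)C)/C=C(\C)CCCSS3
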